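The earlier runs and the new flask stem from a simulated flask for an exercise; noise was put on by code.

Late in the maple run the target is still climbing: from 2.00 min to 3.00 min it gains 11 percentage points and you see no level, so treat the curve up to the asked time as one exponential approach.

| flask | starting material | partner | remark | time |
|---|---|---|---|---|
| maple | 0.25 M | 0.25 M | run made earlier |  |
| oak | 0.25 M | 0.35 M | run made earlier |  |
| birch | 0.25 M | 0.55 M | run made earlier |  |
| Friday's | 0.25 M | 0.250 M (fed, over 2.0 min) | all else is in the flask from the start; the feed brings no volume worth counting | 3.0 min |
| Sunday's | 0.25 M (fed, over 2.0 min) | 0.250 M | all else is in the flask from the start; the feed brings no volume worth counting | 3.0 min |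
| Tuesday's | 0.25 M | 0.250 M | everything together at the start | 3.0 min |

| maple: time / min | maple: target / % | oak: time / min | oak: target / % | birch: time / min | birch: target / % |
|---|---|---|---|---|---|
| 0.250 | 2.4 | 0.250 | 5.7 | 0.667 | 13.9 |
| 0.833 | 12.5 | 0.500 | 8.0 | 1.33 | 22.4 |
| 1.33 | 21.1 | 1.00 | 17.9 | 2.00 | 32.3 |
| 2.00 | 27.2 | 2.00 | 29.0 | 3.00 | 42.8 |
| 3.00 | 37.7 | 4.00 | 44.7 | 4.00 | 49.6 |

(standard deviation of a reading: 1 percentage point)

1. which flask leads in amount of target, in percent of the starting material charged ("all alike" within 1.5 percentage points) (Friday's / Sunday's / Tuesday's / all alike)
2. how much target is there at the end, in percent of the starting material charged: Friday's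
3. how much target is there at the end, in percent of the starting material charged: Sunday's
4. how much target is there at the end, in percent of the starting material charged: Tuesday's

- the earlier runs were read with a standard deviation of 1 points

The last maple reading gives an apparent first-order constant, minus the logarithm of the unconverted share over the time:

k = 0.158 min⁻¹

The birch run, read at the same time, gives a weak apparent order in c partner:

n = 0.210

Tuesday's repeats maple, so I read 37.7% for it. I reckon a steady feed of starting material as if the charge fell in at mid-feed, so for Sunday's:

τ = 2.00 min

This τ is the effective time, the point on the maple curve where, by this reckoning, Sunday's ends, and it gives Sunday's 27.1%.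

Now draw Sunday's curve by this reckoning. It starts flat. Taking the fed material as unreacted, the target made by the end of the feed is 15.8%. That amount grows with the square of time, so its mean is a third of this, and putting that back gives 14.1%. There is the knee, at 2.0 min. The slope then falls from 0.136 min⁻¹ of the charge, and Sunday's curve ends at 26.6%, which I keep as my figure for Sunday's.

In Friday's I let each feed minute count by the share of c partner fed so far, to the power n, so:

τ = 2.65 min

That gives Friday's 34.2%.

The forecast says Tuesday's leads, with 38%, 32% and 28% for Tuesday's, Friday's and Sunday's. Its Friday's lies below mine. Of Sunday's it says: “the starting material arrives late, so it has less time to react”.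

The flask gives Tuesday's 37.2%, Friday's 33.7% and Sunday's 28.3%, so Tuesday's leads, by 3.5 points over Friday's against a margin of 1.5 points.

    starting material → intermediate (k = 0.00510 s⁻¹)
    2 intermediate → homo product (k = 0.0350 L mol⁻¹ s⁻¹)
    partner → decomposition product (k = 2.50 × 10⁻⁵ s⁻¹)
    starting material + intermediate → side product (k = 0.0390 L mol⁻¹ s⁻¹)
    target ⇌ isomer of the product (K = 0.360, k = 0.0150 s⁻¹)
    partner + intermediate → target (k = 0.370 L mol⁻¹ s⁻¹)

At the end Friday's holds 14.7% of side product and Tuesday's 9.04%, in percent of the starting material charged, where one side product counts as two. Feed Sunday's over 0.600 min instead, and the effective time becomes 2.70 min, which predicts 34.7%; that flask gives 34.9%.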